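**Retrosynthetic overview**
- The target is the all-cis (2S,4R,6S)-2-aryl-6-(2-arylethyl)oxan-4-ol. The three phenols are unmasked last, and the equatorial C4 alcohol is traced back to the 2,6-cis oxan-4-one (axial hydride delivery).
- The oxane ring, the only ring made in the route, is cut at C2–C3 and at O1–C6. A catalytic asymmetric hetero-Diels–Alder reaction joins a silylated 3,4-dihydroxy-5-methoxybenzaldehyde (C2 and O1) with an (E)-2-silyloxy-1,3-diene (C3 to C6 with the arylethyl arm) and sets C2 and C6.
- Enabling feature: in the oxane ring the C4 oxygen stands 1,3 to the ring oxygen O1 through both C3 and C5, and C2 and C6 are cis CH centres. C3–C4(O)=C5–C6 is therefore a latent silyl dienol ether and C2–O1 a latent aryl aldehyde carbonyl.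
- The diene is made from methyl dihydroferulate by silylation, partial reduction, Wittig olefination and enol silylation.

Key step: step 6

Remark (assumption): the catalyst of step 6 is chloro[(1S,2R)-1-{[3-(1-adamantyl)-5-methyl-2-oxidobenzylidene]amino}indan-2-olato]chromium, a trivalent chromium complex, CrCl(C27H29NO2); its (1S,2R) antipode is assumed, by analogy with the facial sense known for this catalyst family, to give the 2S centre, and the (1R,2S) antipode would be used if a first run (Mosher ester analysis of 10) shows the opposite sense.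

**Step 1**
Reactants: 1 3,4-dihydroxy-5-methoxybenzaldehyde
Product: 2 3,4-bis(tert-butyldimethylsilyloxy)-5-methoxybenzaldehyde
Conditions: TBSCl (2.4 equiv), imidazole, DMF, rt
Reagents that add atoms: tert-butyldimethylsilyl chloride, CC(C)(C)[Si](C)(C)Cl
Why: Imidazole-promoted O-silylation of both phenols (silyl ether formation) should leave the aldehyde untouched, and the crowded para silyloxy group is twisted out of conjugation, which keeps the carbonyl electrophilic for step 6.

**Step 2**
Reactants: 3 methyl 3-(4-hydroxy-3-methoxyphenyl)propanoate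
Product: 4 methyl 3-[4-(tert-butyldimethylsilyloxy)-3-methoxyphenyl]propanoate
Conditions: TBSCl (1.2 equiv), imidazole, DMF, rt
Reagents that add atoms: tert-butyldimethylsilyl chloride, CC(C)(C)[Si](C)(C)Cl
Why: Phenol silylation (silyl ether formation) removes the acidic proton that would otherwise consume the hydride, ylide and silyl triflate of the following steps.

**Step 3**
Reactants: 4 methyl 3-[4-(tert-butyldimethylsilyloxy)-3-methoxyphenyl]propanoate
Product: 5 3-[4-(tert-butyldimethylsilyloxy)-3-methoxyphenyl]propanal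
Conditions: i-Bu2AlH (1.05 equiv), CH2Cl2, −78 °C; then MeOH, aq. potassium sodium tartrate
Reagents that add atoms: none
Why: Partial reduction of a methyl ester by DIBAL-H at −78 °C should stop at the tetrahedral aluminium hemiacetal, which releases the aldehyde only on work-up.

**Step 4**
Reactants: 5 3-[4-(tert-butyldimethylsilyloxy)-3-methoxyphenyl]propanal
Product: 6 (E)-6-[4-(tert-butyldimethylsilyloxy)-3-methoxyphenyl]hex-3-en-2-one
Conditions: Ph3P=CHC(O)CH3 (1.3 equiv), toluene, 80 °C
Reagents that add atoms: 1-(triphenylphosphoranylidene)propan-2-one, CC(=O)C=P(c1ccccc1)(c1ccccc1)c1ccccc1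
Why: Wittig olefination with the stabilised acetonyl ylide should give the E-enone, because reversible oxaphosphetane formation favours the trans alkene.

**Step 5**
Reactants: 6 (E)-6-[4-(tert-butyldimethylsilyloxy)-3-methoxyphenyl]hex-3-en-2-one
Product: 7 (E)-6-[4-(tert-butyldimethylsilyloxy)-3-methoxyphenyl]-2-(triethylsilyloxy)hexa-1,3-diene
Conditions: TESOTf (1.3 equiv), Et3N (2 equiv), Et2O, −78 to 0 °C; filtration through base-washed alumina, used directly
Reagents that add atoms: triethylsilyl trifluoromethanesulfonate, CC[Si](CC)(CC)OS(=O)(=O)C(F)(F)F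
Why: Soft enolisation (O-silylation, then kinetic deprotonation of the methyl group by the amine) should give the cross-conjugated silyl dienol ether with the E alkene retained.

**Step 6**
Reactants: 2 3,4-bis(tert-butyldimethylsilyloxy)-5-methoxybenzaldehyde; 7 (E)-6-[4-(tert-butyldimethylsilyloxy)-3-methoxyphenyl]-2-(triethylsilyloxy)hexa-1,3-diene
Product: 9 (2S,6S)-2-[3,4-bis(tert-butyldimethylsilyloxy)-5-methoxyphenyl]-6-{2-[4-(tert-butyldimethylsilyloxy)-3-methoxyphenyl]ethyl}oxan-4-one, via silyl enol ether cycloadduct 8 (not isolated)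
Conditions: CrCl(L*) (10 mol%; L* = (1S,2R)-1-{[3-(1-adamantyl)-5-methyl-2-oxidobenzylidene]amino}indan-2-olate, C27H29NO2), 4 Å MS, acetone (minimal), rt; then TFA (cat.), wet CH2Cl2, 0 °C
Reagents that add atoms: none
Why: The trivalent chromium centre binds the aldehyde oxygen of 2, and diene 7 adds through a concerted, asynchronous (4+2) transition state in which the nucleophilic CH2 terminus bonds to the carbonyl carbon (C2–C3) while the carbonyl oxygen bonds to the alkyl-bearing diene terminus (O1–C6); catalytic acid then hydrolyses enol silane 8 to ketone 9. The closest known reaction type is the chromium Schiff-base catalysed enantioselective hetero-Diels–Alder reaction of aldehydes, aryl aldehydes included, with 2-silyloxy-1,3-dienes, an established entry to 2,6-cis-oxan-4-ones. The oxane ring is closed by intermolecular (4+2) cycloaddition. C2 is set by the catalyst, which exposes one face of the bound aldehyde (expected to lead to 2S with the (1S,2R) ligand), and C6 is set relative to C2 by the endo transition state together with the E geometry of the diene, which should place the aryl and arylethyl groups cis. The step needs regio-, endo- and enantioselectivity and a chemoselective hydrolysis: the 2-silyloxy group polarises the diene so that only one orientation is productive, the formyl group has no ortho substituent and the para silyloxy group is out of plane so that the aldehyde stays reactive, and the triethylsilyl enol ether is far more acid-labile than the three aryl tert-butyldimethylsilyl ethers.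

**Step 7**
Reactants: 9 (2S,6S)-2-[3,4-bis(tert-butyldimethylsilyloxy)-5-methoxyphenyl]-6-{2-[4-(tert-butyldimethylsilyloxy)-3-methoxyphenyl]ethyl}oxan-4-one
Product: 10 (2S,4R,6S)-2-[3,4-bis(tert-butyldimethylsilyloxy)-5-methoxyphenyl]-6-{2-[4-(tert-butyldimethylsilyloxy)-3-methoxyphenyl]ethyl}oxan-4-ol
Conditions: NaBH4, MeOH/THF, −78 to −40 °C
Reagents that add atoms: none
Why: Substrate-controlled ketone reduction: the small hydride should add along the axial trajectory of the chair oxanone whose C2 and C6 groups are equatorial, giving the equatorial, all-cis (4R) alcohol, while the low temperature protects the aryl silyl ethers from methoxide.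

**Step 8**
Reactants: 10 (2S,4R,6S)-2-[3,4-bis(tert-butyldimethylsilyloxy)-5-methoxyphenyl]-6-{2-[4-(tert-butyldimethylsilyloxy)-3-methoxyphenyl]ethyl}oxan-4-ol
Product: 11 5-{(2S,4R,6S)-4-hydroxy-6-[2-(4-hydroxy-3-methoxyphenyl)ethyl]oxan-2-yl}-3-methoxybenzene-1,2-diol
Conditions: Bu4NF (3.5 equiv), AcOH (3.5 equiv), THF, 0 °C, argon
Reagents that add atoms: none
Why: Fluoride-mediated cleavage of the three aryl silyl ethers (desilylation) touches no stereocentre, and the acetic acid buffer protonates the phenoxides at once, which should protect the catechol from air oxidation.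

**Compound list**
1 | 3,4-dihydroxy-5-methoxybenzaldehyde | COc1cc(C=O)cc(O)c1O | starting material
2 | 3,4-bis(tert-butyldimethylsilyloxy)-5-methoxybenzaldehyde | COc1cc(C=O)cc(O[Si](C)(C)C(C)(C)C)c1O[Si](C)(C)C(C)(C)C | intermediate
3 | methyl 3-(4-hydroxy-3-methoxyphenyl)propanoate | COC(=O)CCc1ccc(O)c(OC)c1 | starting material
4 | methyl 3-[4-(tert-butyldimethylsilyloxy)-3-methoxyphenyl]propanoate | COC(=O)CCc1ccc(O[Si](C)(C)C(C)(C)C)c(OC)c1 | intermediate
5 | 3-[4-(tert-butyldimethylsilyloxy)-3-methoxyphenyl]propanal | O=CCCc1ccc(O[Si](C)(C)C(C)(C)C)c(OC)c1 | intermediate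
6 | (E)-6-[4-(tert-butyldimethylsilyloxy)-3-methoxyphenyl]hex-3-en-2-one | CC(=O)/C=C/CCc1ccc(O[Si](C)(C)C(C)(C)C)c(OC)c1 | intermediate
7 | (E)-6-[4-(tert-butyldimethylsilyloxy)-3-methoxyphenyl]-2-(triethylsilyloxy)hexa-1,3-diene | C=C(O[Si](CC)(CC)CC)/C=C/CCc1ccc(O[Si](C)(C)C(C)(C)C)c(OC)c1 | intermediate
8 | (2S,6S)-2-[3,4-bis(tert-butyldimethylsilyloxy)-5-methoxyphenyl]-6-{2-[4-(tert-butyldimethylsilyloxy)-3-methoxyphenyl]ethyl}-4-(triethylsilyloxy)-3,6-dihydro-2H-pyran | COc1cc(CC[C@H]2C=C(O[Si](CC)(CC)CC)C[C@@H](c3cc(O[Si](C)(C)C(C)(C)C)c(O[Si](C)(C)C(C)(C)C)c(OC)c3)O2)ccc1O[Si](C)(C)C(C)(C)C | intermediate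
9 | (2S,6S)-2-[3,4-bis(tert-butyldimethylsilyloxy)-5-methoxyphenyl]-6-{2-[4-(tert-butyldimethylsilyloxy)-3-methoxyphenyl]ethyl}oxan-4-one | COc1cc(CC[C@H]2CC(=O)C[C@@H](c3cc(O[Si](C)(C)C(C)(C)C)c(O[Si](C)(C)C(C)(C)C)c(OC)c3)O2)ccc1O[Si](C)(C)C(C)(C)C | intermediate
10 | (2S,4R,6S)-2-[3,4-bis(tert-butyldimethylsilyloxy)-5-methoxyphenyl]-6-{2-[4-(tert-butyldimethylsilyloxy)-3-methoxyphenyl]ethyl}oxan-4-ol | COc1cc(CC[C@H]2C[C@@H](O)C[C@@H](c3cc(O[Si](C)(C)C(C)(C)C)c(O[Si](C)(C)C(C)(C)C)c(OC)c3)O2)ccc1O[Si](C)(C)C(C)(C)C | intermediate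
11 | 5-{(2S,4R,6S)-4-hydroxy-6-[2-(4-hydroxy-3-methoxyphenyl)ethyl]oxan-2-yl}-3-methoxybenzene-1,2-diol | COc1cc(CC[C@H]2C[C@@H](O)C[C@@H](c3cc(O)c(O)c(OC)c3)O2)ccc1O | target

Total step count: 8
Longest linear sequence: 7 steps (steps 2 to 8, from 3 to 11)

**Steps most likely to fail**

Step 6. The cycloaddition may be slow, because an aryl aldehyde is only moderately electrophilic towards a mono-oxygenated diene; slow turnover would allow hydrolysis of the diene and erosion of enantiofacial control. The fallback forms the same two bonds stepwise and sets out from enone 6 and aldehyde 2. An Ipc2BCl/Et3N-mediated asymmetric boron aldol addition (Et2O, −78 °C, oxidative work-up with H2O2 at pH 7), with the Ipc2BCl antipode that directs attack on the Si face of the aldehyde, should give (1S,4E)-1-[3,4-bis(tert-butyldimethylsilyloxy)-5-methoxyphenyl]-7-[4-(tert-butyldimethylsilyloxy)-3-methoxyphenyl]-1-hydroxyhept-4-en-3-one F1. Acid-catalysed 6-endo-trig oxa-Michael cyclisation (Amberlyst-15, CH2Cl2, rt) under thermodynamic control should then place both ring substituents equatorial, and the route is rejoined at 9.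

Step 5. Enolisation may partly take the γ-CH2 route to the linear conjugated dienol ether, and the silyl dienol ether may hydrolyse back to the enone during isolation. The fallback avoids the diene altogether; it sets out from aldehyde 5 (with aldehyde 2 as partner) and comes back at 10. Brown allylation of 5 with the Ipc2B(allyl) antipode that attacks the Re face (expected: the (+)-reagent, from (+)-Ipc2BOMe and CH2=CHCH2MgBr, Et2O, −78 °C, then NaOH/H2O2) should give (3S)-1-[4-(tert-butyldimethylsilyloxy)-3-methoxyphenyl]hex-5-en-3-ol F2. Prins cyclisation of F2 with 2 (TFA, CH2Cl2, 0 °C) through a chair oxocarbenium ion with equatorial substituents and equatorial trapping should give (2S,4R,6S)-2-[3,4-bis(tert-butyldimethylsilyloxy)-5-methoxyphenyl]-6-{2-[4-(tert-butyldimethylsilyloxy)-3-methoxyphenyl]ethyl}oxan-4-yl trifluoroacetate F3. Mild methanolysis (Et3N, MeOH, 0 °C) then gives 10.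

Step 7. Facial selectivity of hydride delivery may be insufficient, and methoxide may strip aryl silyl ethers. The fallback makes the wrong epimer on purpose and inverts it; it sets out from 9 and comes back at 10. Reduction with the bulky hydride LiBH(s-Bu)3 (THF, −78 °C), which attacks equatorially, should give the axial alcohol (2S,4S,6S)-2-[3,4-bis(tert-butyldimethylsilyloxy)-5-methoxyphenyl]-6-{2-[4-(tert-butyldimethylsilyloxy)-3-methoxyphenyl]ethyl}oxan-4-ol F4. Mitsunobu inversion with benzoic acid (PPh3, DIAD, THF, 0 °C to rt) should give the equatorial ester (2S,4R,6S)-2-[3,4-bis(tert-butyldimethylsilyloxy)-5-methoxyphenyl]-6-{2-[4-(tert-butyldimethylsilyloxy)-3-methoxyphenyl]ethyl}oxan-4-yl benzoate F5. Reductive ester cleavage with i-Bu2AlH (CH2Cl2, −78 °C) then gives 10.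

**Further compounds**
F1 | step 6 | (1S,4E)-1-[3,4-bis(tert-butyldimethylsilyloxy)-5-methoxyphenyl]-7-[4-(tert-butyldimethylsilyloxy)-3-methoxyphenyl]-1-hydroxyhept-4-en-3-one | COc1cc(CC/C=C/C(=O)C[C@@H](c2cc(O[Si](C)(C)C(C)(C)C)c(O[Si](C)(C)C(C)(C)C)c(OC)c2)O)ccc1O[Si](C)(C)C(C)(C)C
F2 | step 5 | (3S)-1-[4-(tert-butyldimethylsilyloxy)-3-methoxyphenyl]hex-5-en-3-ol | COc1cc(CC[C@H](O)CC=C)ccc1O[Si](C)(C)C(C)(C)C
F3 | step 5 | (2S,4R,6S)-2-[3,4-bis(tert-butyldimethylsilyloxy)-5-methoxyphenyl]-6-{2-[4-(tert-butyldimethylsilyloxy)-3-methoxyphenyl]ethyl}oxan-4-yl trifluoroacetate | COc1cc(CC[C@H]2C[C@@H](OC(=O)C(F)(F)F)C[C@@H](c3cc(O[Si](C)(C)C(C)(C)C)c(O[Si](C)(C)C(C)(C)C)c(OC)c3)O2)ccc1O[Si](C)(C)C(C)(C)C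
F4 | step 7 | (2S,4S,6S)-2-[3,4-bis(tert-butyldimethylsilyloxy)-5-methoxyphenyl]-6-{2-[4-(tert-butyldimethylsilyloxy)-3-methoxyphenyl]ethyl}oxan-4-ol | COc1cc(CC[C@H]2C[C@H](O)C[C@@H](c3cc(O[Si](C)(C)C(C)(C)C)c(O[Si](C)(C)C(C)(C)C)c(OC)c3)O2)ccc1O[Si](C)(C)C(C)(C)C
F5 | step 7 | (2S,4R,6S)-2-[3,4-bis(tert-butyldimethylsilyloxy)-5-methoxyphenyl]-6-{2-[4-(tert-butyldimethylsilyloxy)-3-methoxyphenyl]ethyl}oxan-4-yl benzoate | COc1cc(CC[C@H]2C[C@@H](OC(=O)c4ccccc4)C[C@@H](c3cc(O[Si](C)(C)C(C)(C)C)c(O[Si](C)(C)C(C)(C)C)c(OC)c3)O2)ccc1O[Si](C)(C)C(C)(C)C
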